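**Plan**

- Retrosynthetic cuts: first the C3–CH2CO2H bond of the 1,2-dioxolane, then the O–O ring (back to a hydroperoxy ketone, an oxetane and a 1,3-diol), then the C5–CH2 bond to the side chain, and finally every C–C bond of the chain, one carbon at a time, back to the CH2–CH(CH3) bond next to the 4-phenylbutyl group.
- Forward: the chain is grown from the phenyl end by boron-to-carbon 1,2-shifts, C5 of the dioxolane is added in the same way as a tertiary carbinol, and the dioxolane (the only ring made) is closed in the penultimate step before the acetic acid arm is attached.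
- Enabling feature: both CH(CH3) methines of the chain and C5 of the 1,2-dioxolane are methyl-bearing carbons flanked only by CH2 groups, so each is the carbinol carbon of an ethyl or 2-alkyl benzoate and can be brought in as a chiral lithium carbenoid.
- Stereochemistry: the far CH(CH3) comes from (+)-sparteine and the near CH(CH3) from (−)-sparteine. C5 is bought with (2S,4S)-pentane-2,4-diol and carried through a Mitsunobu inversion, a stereospecific 1,2-shift and an invertive oxetane opening by H2O2. C3 is set by the chiral counter-anion in the last step.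

Key step: step 2

Assumption: ethyl 2,4,6-triisopropylbenzoate, 1,1-bis(trimethylsilyloxy)ethene and the IDPi acid are treated as catalogue reagents (each is otherwise a short, routine preparation from catalogue chemicals).

**Route**

Step 1
Reactants: 1 4-phenyl-1-butene
Product: 2 4,4,5,5-tetramethyl-2-(4-phenylbutyl)-1,3,2-dioxaborolane
Conditions: HBpin (1.2 equiv), [Ir(cod)Cl]2 (1.5 mol %), dppm (3 mol %), CH2Cl2, rt
Reagents that add atoms: pinacolborane, B1OC(C)(C)C(C)(C)O1
Why: Iridium-catalysed anti-Markovnikov hydroboration of a terminal alkene should give the linear primary boronic ester; no stereocentre is formed.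

Step 2
Reactants: 2 4,4,5,5-tetramethyl-2-(4-phenylbutyl)-1,3,2-dioxaborolane; 3 ethyl 2,4,6-triisopropylbenzoate
Product: 6 (S)-4,4,5,5-tetramethyl-2-(6-phenylhexan-2-yl)-1,3,2-dioxaborolane, via lithiated ethyl benzoate 4 (not isolated), via boronate complex 5 (not isolated)
Conditions: 3 (1.3 equiv), sBuLi (1.3 equiv), (+)-sparteine (1.3 equiv), Et2O, −78 °C, 5 h; then 2 (1.0 equiv), −78 °C, 1 h; then reflux, 3 h
Reagents that add atoms: none
Why: sBuLi complexed by (+)-sparteine removes one enantiotopic α-proton of 3 to give the configurationally stable (R)-α-lithio ester 4, which adds to the boron of 2 with retention to give boronate complex 5. On warming, the 4-phenylbutyl group shifts from boron to carbon antiperiplanar to the departing 2,4,6-triisopropylbenzoate (1,2-metallate rearrangement, inversion at carbon), which forms the CH2–CH(CH3) bond and leaves boron on the new stereocentre for the next homologation. The closest known reaction type is the sparteine-mediated lithiation–borylation of primary alkyl pinacol boronates with lithiated alkyl benzoates (a reagent-controlled Matteson-type homologation); no ring is closed. The new CH(CH3) stereocentre is set by the reagent alone, since 2 is achiral: (+)-sparteine selects the proton, and retention followed by inversion transmits that choice. The step needs discrimination between two enantiotopic protons and exactly one insertion; the first is secured by sparteine, the second by the hindered benzoate (no attack at C=O, and the ate complex is stable at −78 °C, so excess carbenoid is gone before the shift occurs) and by the unhindered primary CH2–B group of 2.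

Step 3
Reactants: 6 (S)-4,4,5,5-tetramethyl-2-(6-phenylhexan-2-yl)-1,3,2-dioxaborolane
Product: 8 (R)-4,4,5,5-tetramethyl-2-(2-methyl-6-phenylhexyl)-1,3,2-dioxaborolane, via chloromethyl boronate complex 7 (not isolated)
Conditions: BrCH2Cl (2.5 equiv), nBuLi (2.0 equiv), Et2O, −78 °C; then rt, 2 h
Reagents that add atoms: bromochloromethane, ClCBr
Why: Matteson homologation: chloromethyllithium made in the flask adds to boron and the secondary alkyl group migrates with loss of chloride, with retention at the migrating stereocentre (the descriptor changes only through priority).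

Step 4
Reactants: 8 (R)-4,4,5,5-tetramethyl-2-(2-methyl-6-phenylhexyl)-1,3,2-dioxaborolane
Product: 10 (R)-4,4,5,5-tetramethyl-2-(3-methyl-7-phenylheptyl)-1,3,2-dioxaborolane, via chloromethyl boronate complex 9 (not isolated)
Conditions: BrCH2Cl (2.5 equiv), nBuLi (2.0 equiv), Et2O, −78 °C; then rt, 2 h
Reagents that add atoms: bromochloromethane, ClCBr
Why: Second Matteson one-carbon homologation of a primary pinacol boronate; the ate complex rearranges only on warming, after excess carbenoid has decomposed, so a single CH2 should be inserted.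

Step 5
Reactants: 10 (R)-4,4,5,5-tetramethyl-2-(3-methyl-7-phenylheptyl)-1,3,2-dioxaborolane
Product: 12 (R)-4,4,5,5-tetramethyl-2-(4-methyl-8-phenyloctyl)-1,3,2-dioxaborolane, via chloromethyl boronate complex 11 (not isolated)
Conditions: BrCH2Cl (2.5 equiv), nBuLi (2.0 equiv), Et2O, −78 °C; then rt, 2 h
Reagents that add atoms: bromochloromethane, ClCBr
Why: Third Matteson homologation, which completes the three-methylene spacer between the two methyl-bearing carbons.

Step 6
Reactants: 12 (R)-4,4,5,5-tetramethyl-2-(4-methyl-8-phenyloctyl)-1,3,2-dioxaborolane; 3 ethyl 2,4,6-triisopropylbenzoate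
Product: 15 4,4,5,5-tetramethyl-2-[(2R,6S)-6-methyl-10-phenyldecan-2-yl]-1,3,2-dioxaborolane, via lithiated ethyl benzoate 13 (not isolated), via boronate complex 14 (not isolated)
Conditions: 3 (1.3 equiv), sBuLi (1.3 equiv), (−)-sparteine (1.3 equiv), Et2O, −78 °C, 5 h; then 12 (1.0 equiv), −78 °C, 1 h; then reflux, 3 h
Reagents that add atoms: none
Why: Second sparteine-mediated lithiation–borylation; (−)-sparteine gives the (S)-carbenoid and hence the (R)-configured C–B centre under reagent control, the remote first stereocentre having no influence.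

Step 7
Reactants: 15 4,4,5,5-tetramethyl-2-[(2R,6S)-6-methyl-10-phenyldecan-2-yl]-1,3,2-dioxaborolane
Product: 17 2-[(2S,6S)-2,6-dimethyl-10-phenyldecyl]-4,4,5,5-tetramethyl-1,3,2-dioxaborolane, via chloromethyl boronate complex 16 (not isolated)
Conditions: BrCH2Cl (2.5 equiv), nBuLi (2.0 equiv), Et2O, −78 °C; then rt, 2 h
Reagents that add atoms: bromochloromethane, ClCBr
Why: Matteson homologation with retention at the migrating secondary carbon installs the CH2 that will become the link to the dioxolane.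

Step 8
Reactants: 18 (2S,4S)-pentane-2,4-diol
Product: 19 (2S,4S)-4-[(tert-butyldimethylsilyl)oxy]pentan-2-ol
Conditions: NaH (1.0 equiv), THF, rt; then TBSCl (1.0 equiv), rt
Reagents that add atoms: tert-butyldimethylsilyl chloride, CC(C)(C)[Si](C)(C)Cl
Why: Monosilylation of a diol through its monosodium alkoxide; the two hydroxyls of the C2-symmetric diol are homotopic, so only one monoether can form.

Step 9
Reactants: 19 (2S,4S)-4-[(tert-butyldimethylsilyl)oxy]pentan-2-ol
Product: 20 (2R,4S)-4-[(tert-butyldimethylsilyl)oxy]pentan-2-yl 2,4,6-triisopropylbenzoate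
Conditions: 2,4,6-triisopropylbenzoic acid (1.3 equiv), PPh3 (1.3 equiv), DIAD (1.3 equiv), THF, 0 °C → rt
Reagents that add atoms: 2,4,6-triisopropylbenzoic acid, CC(C)c1cc(C(C)C)c(C(=O)O)c(C(C)C)c1
Why: Mitsunobu esterification of a secondary alcohol with the hindered acid should proceed with clean inversion to the (R)-ester.

Step 10
Reactants: 17 2-[(2S,6S)-2,6-dimethyl-10-phenyldecyl]-4,4,5,5-tetramethyl-1,3,2-dioxaborolane; 20 (2R,4S)-4-[(tert-butyldimethylsilyl)oxy]pentan-2-yl 2,4,6-triisopropylbenzoate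
Product: 24 (2S,4S,6R,10S)-2-[(tert-butyldimethylsilyl)oxy]-4,6,10-trimethyl-14-phenyltetradecan-4-ol, via lithiated benzoate 21 (not isolated), via boronate complex 22 (not isolated), via tertiary boronic ester 23 (not isolated)
Conditions: 20 (1.4 equiv), sBuLi (1.3 equiv), TMEDA (6 equiv), CPME, −60 °C, 2 h; then 17 (1.0 equiv), −60 °C, 1 h, then 45 °C, 14 h; then 2 M NaOH, 30% H2O2, THF, 0 °C → rt
Reagents that add atoms: hydrogen peroxide, OO
Why: Lithiation–borylation of a secondary dialkyl benzoate: α-lithiation and borylation occur with retention, the primary alkyl group migrates with inversion, and oxidation of the tertiary boronic ester occurs with retention, so the tertiary C–O stereocentre is relayed stereospecifically from the purchased diol.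

Step 11
Reactants: 24 (2S,4S,6R,10S)-2-[(tert-butyldimethylsilyl)oxy]-4,6,10-trimethyl-14-phenyltetradecan-4-ol
Product: 25 (2S,4S,6R,10S)-4,6,10-trimethyl-14-phenyltetradecane-2,4-diol
Conditions: TBAF (1.5 equiv), THF, rt
Reagents that add atoms: none
Why: Fluoride cleavage of the silyl ether frees the secondary alcohol without touching any stereocentre.

Step 12
Reactants: 25 (2S,4S,6R,10S)-4,6,10-trimethyl-14-phenyltetradecane-2,4-diol
Product: 27 (2S,4R)-2-[(2R,6S)-2,6-dimethyl-10-phenyldecyl]-2,4-dimethyloxetane, via monotosylate 26 (not isolated)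
Conditions: nBuLi (1.0 equiv), THF, 0 °C; TsCl (1.0 equiv), 0 °C → rt; then nBuLi (1.05 equiv), 0 → 60 °C
Reagents that add atoms: none
Why: One-pot oxetane synthesis from a 1,3-diol: the less hindered secondary alkoxide is sulfonylated and the tertiary alkoxide closes the ring by 4-exo-tet Williamson displacement, with inversion at the secondary carbon and the tertiary C–O bond untouched.

Step 13
Reactants: 27 (2S,4R)-2-[(2R,6S)-2,6-dimethyl-10-phenyldecyl]-2,4-dimethyloxetane
Product: 28 (2R,4R,6R,10S)-4-hydroperoxy-4,6,10-trimethyl-14-phenyltetradecan-2-ol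
Conditions: anhydrous H2O2 in Et2O (10 equiv), TMSOTf (0.3 equiv), Et2O, −78 → 0 °C
Reagents that add atoms: hydrogen peroxide, OO
Why: Lewis-acid-promoted perhydrolysis of an oxetane: H2O2 attacks the silyl-activated ring at the more substituted (tertiary) carbon with inversion, which should install the tertiary C–OOH centre in the configuration of C5 of the target.

Step 14
Reactants: 28 (2R,4R,6R,10S)-4-hydroperoxy-4,6,10-trimethyl-14-phenyltetradecan-2-ol
Product: 29 (2R,4R,6R,10S)-4,6,10-trimethyl-14-phenyl-4-[(triethylsilyl)peroxy]tetradecan-2-ol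
Conditions: Et3SiCl (1.05 equiv), Et3N (1.5 equiv), CH2Cl2, −40 °C
Reagents that add atoms: chlorotriethylsilane, CC[Si](Cl)(CC)CC
Why: Chemoselective O-silylation to a silyl peroxide: the hydroperoxide is far more acidic than the secondary alcohol and should be silylated first at low temperature.

Step 15
Reactants: 29 (2R,4R,6R,10S)-4,6,10-trimethyl-14-phenyl-4-[(triethylsilyl)peroxy]tetradecan-2-ol
Product: 30 (4R,6R,10S)-4,6,10-trimethyl-14-phenyl-4-[(triethylsilyl)peroxy]tetradecan-2-one
Conditions: Dess–Martin periodinane (1.3 equiv), NaHCO3, CH2Cl2, 0 °C → rt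
Reagents that add atoms: none
Why: Dess–Martin oxidation of the secondary alcohol to the methyl ketone; the silyl-capped peroxide should be inert to the iodine reagent.

Step 16
Reactants: 30 (4R,6R,10S)-4,6,10-trimethyl-14-phenyl-4-[(triethylsilyl)peroxy]tetradecan-2-one
Product: 33 (5R)-5-[(2R,6S)-2,6-dimethyl-10-phenyldecyl]-3-methoxy-3,5-dimethyl-1,2-dioxolane (both C3 epimers), via hydroperoxy ketone 31 (not isolated), via dioxolan-3-ol 32 (not isolated)
Conditions: TsOH·H2O (10 mol %), MeOH, 0 °C → rt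
Reagents that add atoms: methanol, CO
Why: Acidic methanolysis removes the silyl group, the free hydroperoxide adds to the ketone (5-exo-trig hemiperketal closure of the dioxolane) and acid-catalysed exchange gives the methyl peroxyketal; the C3 epimer mixture is irrelevant because C3 is ionised in the next step.

Step 17
Reactants: 33 (5R)-5-[(2R,6S)-2,6-dimethyl-10-phenyldecyl]-3-methoxy-3,5-dimethyl-1,2-dioxolane
Product: 35 2-[(3R,5R)-5-[(2R,6S)-2,6-dimethyl-10-phenyldecyl]-3,5-dimethyl-1,2-dioxolan-3-yl]acetic acid, via trimethylsilyl ester 34 (not isolated)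
Conditions: 1,1-bis(trimethylsilyloxy)ethene (1.5 equiv), IDPi acid (N,N'-bis(trifluoromethylsulfonyl) imidodiphosphorimidate built from two 3,3'-diaryl-BINOL units, 3 mol %), CH2Cl2/toluene, −78 °C; then pH 4 buffer
Reagents that add atoms: 1,1-bis(trimethylsilyloxy)ethene, C=C(O[Si](C)(C)C)O[Si](C)(C)C
Why: Proposed new method: the IDPi acid is silylated by the ketene acetal, the silylium/IDPi pair removes methoxide from 33 (as MeOSiMe3) and leaves a planar 3-methyl-1,2-dioxolan-3-ylium ion paired with the confined chiral anion, which blocks one face so that the ketene acetal adds to the other and returns the silyl group (Mukaiyama-type addition under silylium/chiral-counter-anion catalysis); the closest known reactions are IDPi-catalysed additions of silyl ketene acetals to cyclic aliphatic oxocarbenium ions from lactol acetates and Lewis-acid-mediated additions of silyl ketene acetals to 3-alkoxy-1,2-dioxolanes; because the two C5 substituents (CH3 and CH2R) bias the faces only weakly, the catalyst enantiomer (fixed in a two-run screen) should decide C3, and the other three stereocentres are untouched.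

**Compound list**

1 | 4-phenyl-1-butene | C=CCCc1ccccc1 | starting material
2 | 4,4,5,5-tetramethyl-2-(4-phenylbutyl)-1,3,2-dioxaborolane | CC1(C)OB(CCCCc2ccccc2)OC1(C)C | intermediate
3 | ethyl 2,4,6-triisopropylbenzoate | CCOC(=O)c1c(C(C)C)cc(C(C)C)cc1C(C)C | starting material
4 | (R)-1-lithioethyl 2,4,6-triisopropylbenzoate, (+)-sparteine complex | C[C@H](OC(=O)c1c(C(C)C)cc(C(C)C)cc1C(C)C)[Li] | intermediate
5 | lithium boronate complex of 2 with 4 | [Li+].C[C@H](OC(=O)c1c(C(C)C)cc(C(C)C)cc1C(C)C)[B-]1(CCCCc2ccccc2)OC(C)(C)C(C)(C)O1 | intermediate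
6 | (S)-4,4,5,5-tetramethyl-2-(6-phenylhexan-2-yl)-1,3,2-dioxaborolane | C[C@@H](CCCCc1ccccc1)B1OC(C)(C)C(C)(C)O1 | intermediate
7 | lithium (chloromethyl)boronate complex of 6 | [Li+].C[C@@H](CCCCc1ccccc1)[B-]1(CCl)OC(C)(C)C(C)(C)O1 | intermediate
8 | (R)-4,4,5,5-tetramethyl-2-(2-methyl-6-phenylhexyl)-1,3,2-dioxaborolane | C[C@@H](CCCCc1ccccc1)CB1OC(C)(C)C(C)(C)O1 | intermediate
9 | lithium (chloromethyl)boronate complex of 8 | [Li+].C[C@@H](CCCCc1ccccc1)C[B-]1(CCl)OC(C)(C)C(C)(C)O1 | intermediate
10 | (R)-4,4,5,5-tetramethyl-2-(3-methyl-7-phenylheptyl)-1,3,2-dioxaborolane | C[C@@H](CCCCc1ccccc1)CCB1OC(C)(C)C(C)(C)O1 | intermediate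
11 | lithium (chloromethyl)boronate complex of 10 | [Li+].C[C@@H](CCCCc1ccccc1)CC[B-]1(CCl)OC(C)(C)C(C)(C)O1 | intermediate
12 | (R)-4,4,5,5-tetramethyl-2-(4-methyl-8-phenyloctyl)-1,3,2-dioxaborolane | C[C@@H](CCCCc1ccccc1)CCCB1OC(C)(C)C(C)(C)O1 | intermediate
13 | (S)-1-lithioethyl 2,4,6-triisopropylbenzoate, (−)-sparteine complex | C[C@@H](OC(=O)c1c(C(C)C)cc(C(C)C)cc1C(C)C)[Li] | intermediate
14 | lithium boronate complex of 12 with 13 | [Li+].C[C@@H](OC(=O)c1c(C(C)C)cc(C(C)C)cc1C(C)C)[B-]1(CCC[C@@H](C)CCCCc2ccccc2)OC(C)(C)C(C)(C)O1 | intermediate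
15 | 4,4,5,5-tetramethyl-2-[(2R,6S)-6-methyl-10-phenyldecan-2-yl]-1,3,2-dioxaborolane | C[C@@H](CCCCc1ccccc1)CCC[C@@H](C)B1OC(C)(C)C(C)(C)O1 | intermediate
16 | lithium (chloromethyl)boronate complex of 15 | [Li+].C[C@@H](CCCCc1ccccc1)CCC[C@@H](C)[B-]1(CCl)OC(C)(C)C(C)(C)O1 | intermediate
17 | 2-[(2S,6S)-2,6-dimethyl-10-phenyldecyl]-4,4,5,5-tetramethyl-1,3,2-dioxaborolane | C[C@@H](CCCCc1ccccc1)CCC[C@@H](C)CB1OC(C)(C)C(C)(C)O1 | intermediate
18 | (2S,4S)-pentane-2,4-diol | C[C@H](O)C[C@H](C)O | starting material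
19 | (2S,4S)-4-[(tert-butyldimethylsilyl)oxy]pentan-2-ol | C[C@H](O)C[C@H](C)O[Si](C)(C)C(C)(C)C | intermediate
20 | (2R,4S)-4-[(tert-butyldimethylsilyl)oxy]pentan-2-yl 2,4,6-triisopropylbenzoate | C[C@@H](OC(=O)c1c(C(C)C)cc(C(C)C)cc1C(C)C)C[C@H](C)O[Si](C)(C)C(C)(C)C | intermediate
21 | 2-lithio derivative of 20 (tertiary α-lithio benzoate) | C[C@@]([Li])(OC(=O)c1c(C(C)C)cc(C(C)C)cc1C(C)C)C[C@H](C)O[Si](C)(C)C(C)(C)C | intermediate
22 | lithium boronate complex of 17 with 21 | [Li+].C[C@@H](CCCCc1ccccc1)CCC[C@@H](C)C[B-]1(OC(C)(C)C(C)(C)O1)[C@](C)(OC(=O)c1c(C(C)C)cc(C(C)C)cc1C(C)C)C[C@H](C)O[Si](C)(C)C(C)(C)C | intermediate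
23 | tert-butyldimethyl{[(2S,4R,6R,10S)-4,6,10-trimethyl-14-phenyl-4-(4,4,5,5-tetramethyl-1,3,2-dioxaborolan-2-yl)tetradecan-2-yl]oxy}silane | C[C@@H](CCCCc1ccccc1)CCC[C@@H](C)C[C@@](B1OC(C)(C)C(C)(C)O1)(C)C[C@H](C)O[Si](C)(C)C(C)(C)C | intermediate
24 | (2S,4S,6R,10S)-2-[(tert-butyldimethylsilyl)oxy]-4,6,10-trimethyl-14-phenyltetradecan-4-ol | C[C@@H](CCCCc1ccccc1)CCC[C@@H](C)C[C@@](O)(C)C[C@H](C)O[Si](C)(C)C(C)(C)C | intermediate
25 | (2S,4S,6R,10S)-4,6,10-trimethyl-14-phenyltetradecane-2,4-diol | C[C@@H](CCCCc1ccccc1)CCC[C@@H](C)C[C@@](O)(C)C[C@H](C)O | intermediate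
26 | (2S,4S,6R,10S)-4-hydroxy-4,6,10-trimethyl-14-phenyltetradecan-2-yl 4-methylbenzenesulfonate | C[C@@H](CCCCc1ccccc1)CCC[C@@H](C)C[C@@](O)(C)C[C@H](C)OS(=O)(=O)c1ccc(C)cc1 | intermediate
27 | (2S,4R)-2-[(2R,6S)-2,6-dimethyl-10-phenyldecyl]-2,4-dimethyloxetane | C[C@@H](CCCCc1ccccc1)CCC[C@@H](C)C[C@@]1(C)C[C@@H](C)O1 | intermediate
28 | (2R,4R,6R,10S)-4-hydroperoxy-4,6,10-trimethyl-14-phenyltetradecan-2-ol | C[C@@H](CCCCc1ccccc1)CCC[C@@H](C)C[C@](OO)(C)C[C@@H](C)O | intermediate
29 | (2R,4R,6R,10S)-4,6,10-trimethyl-14-phenyl-4-[(triethylsilyl)peroxy]tetradecan-2-ol | C[C@@H](CCCCc1ccccc1)CCC[C@@H](C)C[C@](OO[Si](CC)(CC)CC)(C)C[C@@H](C)O | intermediate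
30 | (4R,6R,10S)-4,6,10-trimethyl-14-phenyl-4-[(triethylsilyl)peroxy]tetradecan-2-one | C[C@@H](CCCCc1ccccc1)CCC[C@@H](C)C[C@](OO[Si](CC)(CC)CC)(C)CC(C)=O | intermediate
31 | (4R,6R,10S)-4-hydroperoxy-4,6,10-trimethyl-14-phenyltetradecan-2-one | C[C@@H](CCCCc1ccccc1)CCC[C@@H](C)C[C@](OO)(C)CC(C)=O | intermediate
32 | (5R)-5-[(2R,6S)-2,6-dimethyl-10-phenyldecyl]-3,5-dimethyl-1,2-dioxolan-3-ol (C3 epimers) | C[C@@H](CCCCc1ccccc1)CCC[C@@H](C)C[C@]1(C)CC(C)(O)OO1 | intermediate
33 | (5R)-5-[(2R,6S)-2,6-dimethyl-10-phenyldecyl]-3-methoxy-3,5-dimethyl-1,2-dioxolane (C3 epimers) | C[C@@H](CCCCc1ccccc1)CCC[C@@H](C)C[C@]1(C)CC(C)(OC)OO1 | intermediate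
34 | trimethylsilyl 2-[(3R,5R)-5-[(2R,6S)-2,6-dimethyl-10-phenyldecyl]-3,5-dimethyl-1,2-dioxolan-3-yl]acetate | C[C@@H](CCCCc1ccccc1)CCC[C@@H](C)C[C@]1(C)C[C@](C)(CC(=O)O[Si](C)(C)C)OO1 | intermediate
35 | 2-[(3R,5R)-5-[(2R,6S)-2,6-dimethyl-10-phenyldecyl]-3,5-dimethyl-1,2-dioxolan-3-yl]acetic acid | C[C@@H](CCCCc1ccccc1)CCC[C@@H](C)C[C@]1(C)C[C@](C)(CC(=O)O)OO1 | target

**Step count and risks**

Total steps: 17. Longest linear sequence: 15 (steps 1–7 and 10–17; steps 8–9 form a two-step branch).

Steps most likely to fail: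

1. Step 17 (proposed new method). The chiral ion pair may give weak or mismatched facial control at the quaternary C3, because the tertiary peroxycarbenium ion is more hindered than the ions of the precedent; the strong acid may also trigger heterolysis of the O–O bond. Fallback with known chemistry: starting from 33, TiCl4-mediated addition of 1-(ethylthio)-1-(trimethylsilyloxy)ethene in CH2Cl2 at −78 °C should give the S-ethyl thioester as both C3 epimers. The (3R) epimer, S-ethyl 2-[(3R,5R)-5-[(2R,6S)-2,6-dimethyl-10-phenyldecyl]-3,5-dimethyl-1,2-dioxolan-3-yl]ethanethioate F1, is separated by chromatography and hydrolysed (LiOH, THF/H2O, 0 °C), which returns to the route at 35.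

2. Step 10. Boronate formation between the hindered tertiary carbenoid and the β-branched pinacol boronate may be slow or reversible, so that the carbenoid decomposes before the 1,2-shift (low conversion, erosion of stereochemical fidelity). Fallback, starting from 17 and building the tertiary carbinol by hydroxyl-directed epoxidation instead:
   - Commercial (S)-pent-3-yn-2-ol is silylated to (S)-tert-butyldimethyl(pent-3-yn-2-yloxy)silane F2, then treated with Cp2ZrHCl followed by I2 to give (S,E)-tert-butyl[(4-iodopent-3-en-2-yl)oxy]dimethylsilane F3.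
   - F3 is lithiated (tBuLi, −78 °C) and added to 17, and the resulting boronate is treated with I2 and NaOMe (Zweifel olefination, inversion of alkene geometry) to give tert-butyl{[(2S,3Z,6R,10S)-4,6,10-trimethyl-14-phenyltetradec-3-en-2-yl]oxy}dimethylsilane F4.
   - TBAF gives (2S,3Z,6R,10S)-4,6,10-trimethyl-14-phenyltetradec-3-en-2-ol F5.
   - mCPBA should epoxidise F5 on the face fixed by the carbinol under A(1,3) strain (threo) to give (1S)-1-[(2R,3S)-3-[(2R,6S)-2,6-dimethyl-10-phenyldecyl]-3-methyloxiran-2-yl]ethan-1-ol F6.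
   - NaAlH2(OCH2CH2OMe)2 opens the epoxide at the carbon next to the carbinol, which returns to the route at 25.

3. Step 13. The activated oxetane may ionise to a free tertiary cation (loss of inversion, E1 elimination), or H2O2 may attack the secondary carbon. Fallback, starting from 25: Dess–Martin oxidation of the secondary alcohol gives (4S,6R,10S)-4-hydroxy-4,6,10-trimethyl-14-phenyltetradecan-2-one F7, and dehydration (MsCl, Et3N, then DBU) gives (6R,10S)-4,6,10-trimethyl-14-phenyltetradec-3-en-2-one F8 as an E/Z mixture. Conjugate addition of H2O2 with a catalytic amine base and hemiperketal closure then gives 32 together with its C5 epimer. Acidic methanol (as in step 16) converts these to 33 and its C5 epimer, which are separated by chromatography; the route is rejoined at 33.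

**Further compounds**

F1 | step 17 | S-ethyl 2-[(3R,5R)-5-[(2R,6S)-2,6-dimethyl-10-phenyldecyl]-3,5-dimethyl-1,2-dioxolan-3-yl]ethanethioate | C[C@@H](CCCCc1ccccc1)CCC[C@@H](C)C[C@]1(C)C[C@](C)(CC(=O)SCC)OO1
F2 | step 10 | (S)-tert-butyldimethyl(pent-3-yn-2-yloxy)silane | CC#C[C@H](C)O[Si](C)(C)C(C)(C)C
F3 | step 10 | (S,E)-tert-butyl[(4-iodopent-3-en-2-yl)oxy]dimethylsilane | C/C(I)=C\[C@H](C)O[Si](C)(C)C(C)(C)C
F4 | step 10 | tert-butyl{[(2S,3Z,6R,10S)-4,6,10-trimethyl-14-phenyltetradec-3-en-2-yl]oxy}dimethylsilane | C[C@@H](CCCCc1ccccc1)CCC[C@@H](C)C/C(C)=C\[C@H](C)O[Si](C)(C)C(C)(C)C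
F5 | step 10 | (2S,3Z,6R,10S)-4,6,10-trimethyl-14-phenyltetradec-3-en-2-ol | C[C@@H](CCCCc1ccccc1)CCC[C@@H](C)C/C(C)=C\[C@H](C)O
F6 | step 10 | (1S)-1-[(2R,3S)-3-[(2R,6S)-2,6-dimethyl-10-phenyldecyl]-3-methyloxiran-2-yl]ethan-1-ol | C[C@@H](CCCCc1ccccc1)CCC[C@@H](C)C[C@]1(C)O[C@@H]1[C@H](C)O
F7 | step 13 | (4S,6R,10S)-4-hydroxy-4,6,10-trimethyl-14-phenyltetradecan-2-one | C[C@@H](CCCCc1ccccc1)CCC[C@@H](C)C[C@@](O)(C)CC(C)=O
F8 | step 13 | (6R,10S)-4,6,10-trimethyl-14-phenyltetradec-3-en-2-one (E/Z mixture) | C[C@@H](CCCCc1ccccc1)CCC[C@@H](C)CC(C)=CC(C)=O
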